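The route rests on disconnecting the Z-configured C13=C14 enoate through a temporary lactone. In labdane numbering the tertiary C9 hydroxyl on ring B and the C15 carbonyl sit on the same side of C13=C14, so they can be tied into a seven-membered ring O–C9–C11–C12–C13=C14–C15 spiro to ring B. Ring-closing metathesis of a C9 acrylate onto the isopropenyl end of the C11–C13 chain forms C13=C14 and fixes its geometry in one operation, because that ring only tolerates a cis olefin. The precursor is a trans-decalin from (R)-carvone bearing the C9 acrylate (equatorial), an axial 3-methylbut-3-enyl chain at C9 and the ring A C2=C3 alkene, which is dihydroxylated last.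

Key step: step 10

Remark: labdane numbering is used for all bicyclic compounds (ring A = C1–C5 with C10, ring B = C5–C10, C16 = methyl on C13, C17 = methyl on C8); α is the face opposite the C10 methyl.
Remark: ethyl (Z)-3-iodoacrylate, 2-methylallylmagnesium chloride (THF solution) and LiN(i-Pr)2 are taken as purchased, and a metal alkoxide, enolate or carboxylate that is merely protonated during aqueous work-up is treated as the salt form of the isolated product.

**Step 1**
Reactants: 1 (R)-carvone; 2 iodomethane
Product: 4 6-methylcarvone (both C6 epimers), via carvone lithium dienolate 3 (not isolated)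
Conditions: LiN(i-Pr)2 (1.05 equiv), THF, −78 °C; then MeI, −78 → 0 °C
Reagents that add atoms: iodomethane, CI
Why: Kinetic α′-deprotonation of the enone by the hindered lithium amide gives the cross-conjugated dienolate, and its C-methylation (enolate alkylation) is reliable for carvone; the configuration at the new C6 centre does not matter because this carbon is enolised again in step 4.

**Step 2**
Reactants: 5 ethyl (Z)-3-iodoprop-2-enoate
Product: 6 (Z)-3-iodoprop-2-en-1-ol
Conditions: i-Bu2AlH (2.2 equiv), CH2Cl2, −78 → 0 °C; aq. potassium sodium tartrate
Reagents that add atoms: none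
Why: Low-temperature 1,2-reduction of the ester by i-Bu2AlH (aluminium hydride ester reduction) stops at the allylic alcohol and leaves the vinyl iodide and its Z geometry untouched.

**Step 3**
Reactants: 6 (Z)-3-iodoprop-2-en-1-ol
Product: 7 (Z)-3-bromo-1-iodoprop-1-ene
Conditions: PBr3 (0.4 equiv), Et2O, 0 °C
Reagents that add atoms: phosphorus tribromide, BrP(Br)Br
Why: Bromination of a primary allylic alcohol through its phosphite ester (SN2 displacement by bromide) proceeds at 0 °C without loss of the Z geometry, and the bromide is used at once.

**Step 4**
Reactants: 4 6-methylcarvone; 7 (Z)-3-bromo-1-iodoprop-1-ene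
Product: 9 (5S,6S)-6-[(2Z)-3-iodoprop-2-en-1-yl]-2,6-dimethyl-5-(prop-1-en-2-yl)cyclohex-2-en-1-one, via 6-methylcarvone lithium enolate 8 (not isolated)
Conditions: LiN(i-Pr)2 (1.0 equiv), THF, −78 °C; then 7, DMPU, −78 → −20 °C
Reagents that add atoms: (Z)-3-bromo-1-iodoprop-1-ene (7), BrC/C=C\I
Why: Enolate alkylation: the tetrasubstituted lithium enolate attacks the allylic bromide by SN2 (the vinyl iodide is inert) on the face opposite the adjacent isopropenyl group, so the quaternary carbon (future C10) carries its methyl cis and the iodoallyl chain trans to the isopropenyl group.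

**Step 5**
Reactants: 9 vinyl iodide enone
Product: 10 trans-fused dienone (C9 ketone, C7=C8 and C2=C3 double bonds; 4,4,8,10β-tetramethyl; 5α-H)
Conditions: Pd(OAc)2 (10 mol%), PPh3 (20 mol%), HCO2Na (3 equiv), n-Bu4NCl, DMF, 80 °C
Reagents that add atoms: none
Why: Reductive Heck cyclisation: zerovalent palladium inserts into the vinyl C–I bond, 6-exo-trig carbopalladation of the isopropenyl group forms the C3–C4 bond and ring A, and the resulting neopentyl-type alkylpalladium, which has no β-hydrogen, is intercepted by formate-derived hydride to give the second C4 methyl; the trans ring fusion follows from the centres fixed in step 4 and no new stereocentre arises.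

**Step 6**
Reactants: 10 trans-fused dienone
Product: 11 decalone (C9 ketone; 4,4,8α,10β-tetramethyl; 5α-H, 8β-H; C2=C3 double bond)
Conditions: LiBH(s-Bu)3 (1.1 equiv), THF, −78 °C; H2O quench; then NaOMe (cat.), MeOH, rt
Reagents that add atoms: none
Why: Conjugate (1,4) hydride reduction of a β-unsubstituted cyclohexenone by the bulky borohydride, whose 1,2-attack is blocked by the quaternary C10, gives an enolate that is protonated on work-up, and methoxide equilibration leaves the C8 methyl equatorial (α) because the axial epimer would clash 1,3-diaxially with the C10 methyl; the isolated C2=C3 alkene is not touched.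

**Step 7**
Reactants: 11 decalone; 12 trimethylsulfonium iodide
Product: 13 spiro-epoxide (oxirane spiro at C9: oxygen β and equatorial, CH2 = C11 α and axial; otherwise as 11)
Conditions: Me3S+ I− (3.0 equiv), KN(SiMe3)2 (2.8 equiv), THF, −10 °C → rt
Reagents that add atoms: trimethylsulfonium iodide, C[S+](C)C.[I-]
Why: Corey–Chaykovsky epoxidation: the small unstabilised sulfur ylide adds irreversibly along the axial trajectory on the α face, away from the axial C10 methyl on the neighbouring carbon, and the betaine closes by intramolecular SN2, so C11 ends up axial (α) and the epoxide oxygen equatorial (β) at the new C9 stereocentre.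

**Step 8**
Reactants: 13 spiro-epoxide; 14 2-methylallylmagnesium chloride
Product: 15 tertiary alcohol (9β-OH; 9α-(3-methylbut-3-en-1-yl); otherwise as 11)
Conditions: 2-methylallylmagnesium chloride (3 equiv), CuI (10 mol%), THF, −30 → 0 °C; aq. NH4Cl
Reagents that add atoms: 2-methylallylmagnesium chloride, CC(=C)C[Mg]Cl
Why: Copper-catalysed SN2 opening of the 1,1-disubstituted epoxide by the allylic Grignard reagent takes place at the methylene carbon C11, the only carbon open to backside attack, so the C9–O bond and its configuration are retained.

**Step 9**
Reactants: 15 tertiary alcohol; 16 acryloyl chloride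
Product: 18 C9 acrylate (9β-acryloyloxy; 9α-(3-methylbut-3-en-1-yl) chain; decalin otherwise unchanged), via C9 lithium alkoxide 17 (not isolated)
Conditions: n-BuLi (1.05 equiv), THF, −78 °C; then acryloyl chloride (1.5 equiv), −78 → 0 °C
Reagents that add atoms: acryloyl chloride, C=CC(=O)Cl
Why: O-Acylation of the preformed lithium alkoxide with the acid chloride (esterification of a tertiary alcohol through its alkoxide) makes up for the poor nucleophilicity of the congested but equatorial C9 hydroxyl, and no stereocentre is affected.

**Step 10**
Reactants: 18 C9 acrylate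
Product: 19 spiro lactone (seven-membered unsaturated lactone O–C9–C11–C12–C13(CH3)=C14–C15(=O); lactone oxygen β at C9, C11 α; ring A C2=C3 retained)
Conditions: second-generation Grubbs catalyst (H2IMes)(PCy3)Cl2Ru=CHPh (10 mol% in two portions), 1,4-benzoquinone (10 mol%), toluene (0.002 M), 100 °C, Ar sparge
Reagents that add atoms: none
Why: The ruthenium benzylidene first exchanges onto one of the two terminal olefins (the acrylate CH=CH2 or the isopropenyl CH2 of the chain), and the new carbene then adds across the other olefin in an intramolecular [2+2] step; cycloreversion of the ruthenacyclobutane expels ethylene and leaves the C13=C14 bond. The closest known reaction type is ring-closing metathesis of acrylate esters onto 1,1-disubstituted alkenes, which gives β-methyl α,β-unsaturated lactones. The ring closed is the seven-membered lactone O–C9–C11–C12–C13=C14–C15, spiro at C9 of ring B, and the mode of closure is olefin-to-olefin ring closure in which both carbons of the new double bond lie inside the ring. No stereocentre is created; the only stereochemical element, the C13=C14 geometry, is controlled by the ring itself, because a seven-membered ring cannot accommodate a trans double bond, so the C9 oxygen and C15 are cis and the C13 methyl is trans to the carbonyl (Z after ring opening). The step needs chemoselectivity over the ring A C2=C3 alkene and over intermolecular metathesis: the first is secured because opening an unstrained cyclohexene has no driving force and simply reverts, the second by high dilution and by the low tendency of gem-disubstituted olefins and acrylates to homodimerise. Both reacting arms sit on the same quaternary carbon C9, which favours cyclisation, and sweeping out ethylene with argon, portionwise catalyst addition and benzoquinone (against ruthenium hydride isomerisation) should carry the slow closure at the crowded tertiary acrylate to completion.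

**Step 11**
Reactants: 19 spiro lactone
Product: 20 hydroxy acid, (2Z)-5-(9β-hydroxy-decalin-9α-yl)-3-methylpent-2-enoic acid (decalin as in 15)
Conditions: Me3SnOH (5 equiv), ClCH2CH2Cl, 70 °C; cold 0.05 M HCl wash
Reagents that add atoms: trimethyltin hydroxide, C[Sn](C)(C)O
Why: Trimethyltin hydroxide mediated hydrolysis (acyl–oxygen cleavage of the lactone) works near neutrality, so no free C9 alkoxide is formed that could add to C13 and the C13=C14 geometry is kept; the lactone carbonyl is unhindered on its acyl side and more electrophilic than an open-chain ester.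

**Step 12**
Reactants: 20 hydroxy acid; 21 (trimethylsilyl)diazomethane
Product: 22 methyl ester of 20 (Z-enoate, free 9β-OH, ring A C2=C3)
Conditions: Me3SiCHN2 (1.5 equiv), PhMe/MeOH, 0 °C
Reagents that add atoms: (trimethylsilyl)diazomethane, C[Si](C)(C)C=[N+]=[N-]
Why: Methylation of the carboxylic acid by the diazoalkane (esterification via protonated diazomethane) is fast and selective for the acid over the tertiary alcohol and needs no base, so the hydroxy enoate is neither cyclised to the tetrahydrofuran nor relactonised.

**Step 13**
Reactants: 22 methyl ester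
Product: 23 CNP0292844.2, methyl (2Z)-5-[(1S,2R,4aS,6S,7R,8aS)-1,6,7-trihydroxy-2,5,5,8a-tetramethyldecahydronaphthalen-1-yl]-3-methylpent-2-enoate
Conditions: OsO4 (5 mol%), N-methylmorpholine N-oxide (1.5 equiv), acetone/H2O, 0 °C → rt; aq. Na2SO3
Reagents that add atoms: osmium tetroxide, O=[Os](=O)(=O)=O; N-methylmorpholine N-oxide, C[N+]1([O-])CCOCC1; water, O
Why: Upjohn syn-dihydroxylation through a [3+2] osmate ester is selective for the electron-rich cis-disubstituted C2=C3 alkene over the electron-poor trisubstituted enoate, and the reagent approaches from the α face because the β face is screened by the axial methyl groups on C10 and C4, which sets C2 and C3 as the 2α,3α-diol.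

**Compound list**

1 | (R)-carvone, (5R)-2-methyl-5-(prop-1-en-2-yl)cyclohex-2-en-1-one | CC1=CC[C@H](CC1=O)C(C)=C | starting material
2 | iodomethane | CI | starting material
3 | carvone lithium dienolate (O–Li on C1, double bonds C1=C6 and C2=C3, carvone numbering; C5 unchanged) | [Li]OC1=C[C@H](C(C)=C)CC=C1C | intermediate
4 | 6-methylcarvone, (5R)-2,6-dimethyl-5-(prop-1-en-2-yl)cyclohex-2-en-1-one, both C6 epimers | O=C1C(C)=CC[C@@H](C(C)=C)C1C | intermediate
5 | ethyl (Z)-3-iodoprop-2-enoate | CCOC(=O)/C=C\I | starting material
6 | (Z)-3-iodoprop-2-en-1-ol | OC/C=C\I | intermediate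
7 | (Z)-3-bromo-1-iodoprop-1-ene | BrC/C=C\I | intermediate
8 | 6-methylcarvone lithium enolate (O–Li on C1, double bonds C1=C6 and C2=C3; C5 unchanged) | [Li]OC1=C(C)[C@H](C(C)=C)CC=C1C | intermediate
9 | (5S,6S)-6-[(2Z)-3-iodoprop-2-en-1-yl]-2,6-dimethyl-5-(prop-1-en-2-yl)cyclohex-2-en-1-one (6-methyl cis, iodoallyl chain trans to the isopropenyl group) | O=C1C(C)=CC[C@@H](C(C)=C)[C@]1(C)C/C=C\I | intermediate
10 | (4aS,8aS)-2,5,5,8a-tetramethyl-4a,5,8,8a-tetrahydronaphthalen-1(4H)-one (trans-fused; C9 ketone, C7=C8 and C2=C3 double bonds, 5α-H, 10β-methyl) | O=C1C(C)=CC[C@H]2C(C)(C)C=CC[C@@]21C | intermediate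
11 | (2R,4aS,8aS)-2,5,5,8a-tetramethyl-3,4,4a,5,8,8a-hexahydronaphthalen-1(2H)-one (C9 ketone, 8α-methyl equatorial, 5α-H, 10β-methyl, C2=C3 double bond) | O=C1[C@H](C)CC[C@H]2C(C)(C)C=CC[C@@]21C | intermediate
12 | trimethylsulfonium iodide | C[S+](C)C.[I-] | starting material
13 | spiro-epoxide of 11 (oxirane spiro at C9, oxygen β and equatorial, CH2 = C11 α and axial; 8α-methyl, 5α-H, 10β-methyl, C2=C3) | C1O[C@]12[C@H](C)CC[C@H]3C(C)(C)C=CC[C@@]32C | intermediate
14 | 2-methylallylmagnesium chloride | CC(=C)C[Mg]Cl | starting material
15 | tertiary alcohol: 9β-hydroxy-9α-(3-methylbut-3-en-1-yl)-4,4,8α,10β-tetramethyl-5α-H trans-decalin with C2=C3 double bond | CC(=C)CC[C@]1(O)[C@H](C)CC[C@H]2C(C)(C)C=CC[C@@]21C | intermediate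
16 | acryloyl chloride (prop-2-enoyl chloride) | C=CC(=O)Cl | starting material
17 | C9 lithium alkoxide of 15 | CC(=C)CC[C@]1(O[Li])[C@H](C)CC[C@H]2C(C)(C)C=CC[C@@]21C | intermediate
18 | C9 acrylate of 15 (9β-acryloyloxy, 9α-(3-methylbut-3-en-1-yl)); ring-closing metathesis precursor | C=CC(=O)O[C@@]1(CCC(C)=C)[C@H](C)CC[C@H]2C(C)(C)C=CC[C@@]21C | intermediate
19 | spiro seven-membered unsaturated lactone (O–C9–C11–C12–C13(CH3)=C14–C15(=O); lactone oxygen β at C9, C11 α; 8α-methyl, 5α-H, 10β-methyl, C2=C3) | O=C1C=C(C)CC[C@]2(O1)[C@H](C)CC[C@H]3C(C)(C)C=CC[C@@]32C | intermediate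
20 | hydroxy acid: (2Z)-3-methyl-5-(9β-hydroxy-4,4,8α,10β-tetramethyl-5α-H-decal-2-en-9α-yl)pent-2-enoic acid | OC(=O)/C=C(/C)CC[C@]1(O)[C@H](C)CC[C@H]2C(C)(C)C=CC[C@@]21C | intermediate
21 | (trimethylsilyl)diazomethane | C[Si](C)(C)C=[N+]=[N-] | starting material
22 | methyl ester of 20 (13Z-enoate, 9β-OH, C2=C3) | COC(=O)/C=C(/C)CC[C@]1(O)[C@H](C)CC[C@H]2C(C)(C)C=CC[C@@]21C | intermediate
23 | CNP0292844.2, methyl (2Z)-5-[(1S,2R,4aS,6S,7R,8aS)-1,6,7-trihydroxy-2,5,5,8a-tetramethyldecahydronaphthalen-1-yl]-3-methylpent-2-enoate (labdane numbering: 2α,3α,9β-triol, 8α-methyl, 5α-H, 10β-methyl, 13Z) | COC(=O)/C=C(/C)CC[C@]1(O)[C@H](C)CC[C@H]2C(C)(C)[C@H](O)[C@H](O)C[C@@]21C | target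

**Step count and risks**

Total step count: 13. Longest linear sequence: 12 steps (steps 2 and 3, then steps 4–13, counted from ethyl (Z)-3-iodoprop-2-enoate 5). The branch from (R)-carvone 1 joins this line at step 4 after a single step (step 1).

Steps most likely to fail:

1. Step 10 (ring-closing metathesis). The carbene may be slow to engage either the crowded tertiary acrylate or the gem-disubstituted olefin, so that catalyst decay and intermolecular metathesis outrun the seven-membered closure. The fallback sets out from epoxide 13 and comes back at methyl ester 22; the Z geometry is then set by syn-carbocupration instead of by a ring. Epoxide 13 is opened at C11 with allenylmagnesium bromide F1 (from propargyl bromide and Mg, cat. HgCl2, Et2O), which reacts through its propargylic position and should give the terminal alkyne F2 (9β-hydroxy, 9α-but-3-yn-1-yl). Double deprotonation (n-BuLi, 2.1 equiv, THF, −78 °C) and C-acylation of the acetylide with methyl chloroformate should give the hydroxy ynoate F3; the hindered C9 alkoxide is expected to stay unacylated at this temperature. Me2CuLi (3 equiv, THF, −78 °C) then adds methyl and copper syn across the triple bond, and protonation at −78 °C (AcOH) replaces copper with retention. The chain and the ester thus end up cis, which is 22, and the route continues with step 13.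

2. Step 9 (acrylation of the C9 hydroxyl). The congested tertiary alkoxide may fail to attack the acid chloride, while the acid chloride or the acrylate is consumed by polymerisation or conjugate addition. The fallback sets out from alcohol 15 and comes back at acrylate 18; it builds the acrylate on oxygen in two stages. Alcohol 15 is heated with (triphenylphosphoranylidene)ketene (Ph3P=C=C=O, toluene, reflux), a slim cumulene electrophile that adds the O–H of hindered alcohols, to give the stabilised phosphorane ester F4 (C9 (triphenylphosphoranylidene)acetate of 15). Wittig reaction of F4 with paraformaldehyde (toluene, 80 °C) installs the terminal methylene and should give 18.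

3. Step 8 (epoxide opening). Lewis-acidic magnesium salts may trigger a Meinwald rearrangement of the 2,2-disubstituted epoxide to the C9 aldehyde faster than substitution at the neopentyl-like C11, and the aldehyde would then consume the Grignard reagent. The fallback sets out from decalone 11 and comes back at alcohol 15, bypassing steps 7 and 8; it makes the C9–C11 bond by carbonyl addition. (3-Methylbut-3-en-1-yl)magnesium bromide F5 (from 4-bromo-2-methylbut-1-ene and Mg, THF) is stirred with anhydrous CeCl3 at −78 °C to curb enolisation and is then added to ketone 11. Addition is expected from the α face, anti to the axial C10 methyl, which gives 15 with the chain α and the hydroxyl β.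

**Further compounds**

F1 | step 10 | allenylmagnesium bromide | C=C=C[Mg]Br
F2 | step 10 | terminal alkyne: 9α-(but-3-yn-1-yl)-9β-hydroxy-4,4,8α,10β-tetramethyl-5α-H trans-decalin with C2=C3 double bond | C#CCC[C@]1(O)[C@H](C)CC[C@H]2C(C)(C)C=CC[C@@]21C
F3 | step 10 | hydroxy ynoate: methyl 5-(9β-hydroxy-4,4,8α,10β-tetramethyl-5α-H-decal-2-en-9α-yl)pent-2-ynoate | COC(=O)C#CCC[C@]1(O)[C@H](C)CC[C@H]2C(C)(C)C=CC[C@@]21C
F4 | step 9 | C9 (triphenylphosphoranylidene)acetate of 15 | O=C(C=P(c1ccccc1)(c1ccccc1)c1ccccc1)O[C@@]1(CCC(C)=C)[C@H](C)CC[C@H]2C(C)(C)C=CC[C@@]21C
F5 | step 8 | (3-methylbut-3-en-1-yl)magnesium bromide | CC(=C)CC[Mg]Br
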